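Ring A is disconnected at C8–C8a, C6–C7 and C4a–C8a into a chiral diazo enone that already carries ring B, the C3 stereocentre and a C2 chloride, and a siloxyalkyne that carries the C8 side chain. One photochemical operation (Wolff rearrangement, [2+2] cycloaddition, 4π opening, 6π closure) builds the whole resorcinol ring. It exploits the fact that ring A (C4a–C8a) has its C8 alkyl chain flanked by the oxygens at C7 and C8a, with a carbon substituent at C4a: exactly the 2-alkyl-3-siloxyphenol that a vinylketene and a siloxyalkyne give. The C8a hydroxyl emerges free and then closes ring C on the chloride; C3 comes from a rhodium/BINAP conjugate arylation.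

Key step: step 15

Atom labels follow isoflavan numbering (ring C: O1, C2, C3, C4; ring A: C4a to C8a; ring B: C1' to C6'). Ar = 2,4-bis(methoxymethoxy)-5-(2-methylbut-3-en-2-yl)phenyl, the protected ring B.

Assumption: (R)-BINAP is taken to give the (R)-lactone in step 6, by transfer of the established facial preference of rhodium–BINAP arylation of cyclic enones and unsaturated lactones; if correlation shows the opposite sense, the (S)-ligand is used.

Step 1
Reactants: 1 4-bromobenzene-1,3-diol
Product: 2 1-bromo-2,4-bis(methoxymethoxy)benzene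
Conditions: MOMCl (2.6 equiv), i-Pr2NEt, CH2Cl2, 0 °C → rt
Reagents that add atoms: chloromethyl methyl ether, COCCl
Why: Williamson-type O-alkylation of both phenols by the reactive chloromethyl ether installs methoxymethyl ethers, which tolerate every basic, organometallic and photochemical step that follows.

Step 2
Reactants: 2 1-bromo-2,4-bis(methoxymethoxy)benzene; 3 2-methylpropanal
Product: 4 2-[2,4-bis(methoxymethoxy)phenyl]-2-methylpropanal
Conditions: [Pd(allyl)Cl]2 (1 mol %), Fe(C5H4PPh2)2 (dppf, 2 mol %), Cs2CO3, dioxane, 80 °C, sealed tube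
Reagents that add atoms: none
Why: Palladium-catalysed α-arylation of the enolate of an α-branched aldehyde forms the aryl–quaternary carbon bond at the only C–Br site, and the product can no longer enolise.

Step 3
Reactants: 4 2-[2,4-bis(methoxymethoxy)phenyl]-2-methylpropanal
Product: 5 2,4-bis(methoxymethoxy)-1-(2-methylbut-3-en-2-yl)benzene
Conditions: Ph3PCH3Br, KOt-Bu, THF, 0 °C → rt
Reagents that add atoms: methyltriphenylphosphonium bromide, C[P+](c1ccccc1)(c1ccccc1)c1ccccc1.[Br-]
Why: Wittig methylenation of the non-enolisable aldehyde with the unstabilised ylide completes the 1,1-dimethylallyl group.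

Step 4
Reactants: 5 2,4-bis(methoxymethoxy)-1-(2-methylbut-3-en-2-yl)benzene
Product: 6 1-bromo-2,4-bis(methoxymethoxy)-5-(2-methylbut-3-en-2-yl)benzene
Conditions: NBS (1.05 equiv), MeCN, 0 °C, dark
Reagents that add atoms: N-bromosuccinimide, O=C1CCC(=O)N1Br
Why: Electrophilic aromatic bromination goes para to one acetal oxygen and ortho to the other, the only doubly activated unhindered carbon, and should be much faster than attack on the hindered monosubstituted alkene.

Step 5
Reactants: 6 1-bromo-2,4-bis(methoxymethoxy)-5-(2-methylbut-3-en-2-yl)benzene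
Product: 8 [2,4-bis(methoxymethoxy)-5-(2-methylbut-3-en-2-yl)phenyl]boronic acid, via aryllithium 7 (not isolated)
Conditions: n-BuLi, THF, −78 °C; B(Oi-Pr)3, −78 °C → rt; aq NH4Cl
Reagents that add atoms: triisopropyl borate, CC(C)OB(OC(C)C)OC(C)C; water, O
Why: Bromine–lithium exchange, fast at −78 °C and assisted by the ortho acetal oxygen, followed by borylation of the aryllithium and mild hydrolysis (lithiation–borylation) gives the boronic acid.

Step 6
Reactants: 8 [2,4-bis(methoxymethoxy)-5-(2-methylbut-3-en-2-yl)phenyl]boronic acid; 9 furan-2(5H)-one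
Product: 10 (4R)-4-Ar-oxolan-2-one
Conditions: [Rh(OH)((R)-BINAP)]2 (3 mol % Rh), 9 (3 equiv), dioxane/H2O 10:1, 40 °C
Reagents that add atoms: none
Why: In this Hayashi–Miyaura asymmetric conjugate addition the aryl–rhodium complex of (R)-BINAP inserts one enantiotopic face of the butenolide C=C and protonolysis of the oxa-π-allyl rhodium releases the lactone, so the ligand sets the future C3 as (R).

Step 7
Reactants: 10 (4R)-4-Ar-oxolan-2-one
Product: 11 (3R)-3-Ar-4-hydroxy-N-methoxy-N-methylbutanamide
Conditions: MeNHOMe·HCl (3 equiv), i-PrMgCl (6 equiv), THF, −20 → 0 °C; cold aq NH4Cl; used at once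
Reagents that add atoms: N,O-dimethylhydroxylamine hydrochloride, CNOC.Cl
Why: Aminolysis of the lactone by the magnesium amide (Weinreb amide formation) opens the ring under basic conditions that spare the acetals, and the stereocentre is not alpha to the carbonyl.

Step 8
Reactants: 11 (3R)-3-Ar-4-hydroxy-N-methoxy-N-methylbutanamide
Product: 12 (3R)-3-Ar-4-chloro-N-methoxy-N-methylbutanamide
Conditions: PPh3, CCl4, MeCN, 0 °C → rt
Reagents that add atoms: tetrachloromethane, ClC(Cl)(Cl)Cl
Why: Appel chlorination replaces the primary hydroxyl by chloride through SN2 attack on the alkoxyphosphonium ion under neutral conditions, at a carbon next to but not at the stereocentre.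

Step 9
Reactants: 12 (3R)-3-Ar-4-chloro-N-methoxy-N-methylbutanamide
Product: 13 (3R)-3-Ar-4-chlorobutanal
Conditions: i-Bu2AlH (1.3 equiv), THF, −78 °C; aq potassium sodium tartrate
Reagents that add atoms: none
Why: Hydride reduction of the Weinreb amide stops at the chelated aluminium hemiaminal, which gives the aldehyde on work-up without touching the alkyl chloride.

Step 10
Reactants: 13 (3R)-3-Ar-4-chlorobutanal
Product: 14 (3E,6R)-6-Ar-7-chlorohept-3-en-2-one
Conditions: Ph3P=CHC(O)CH3 (1.5 equiv), CH2Cl2, rt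
Reagents that add atoms: 1-(triphenylphosphoranylidene)propan-2-one, CC(=O)C=P(c1ccccc1)(c1ccccc1)c1ccccc1
Why: Wittig olefination with the acetyl-stabilised ylide gives the (E)-enone and is too weakly basic to close a cyclopropane from the γ-chloro aldehyde.

Step 11
Reactants: 14 (3E,6R)-6-Ar-7-chlorohept-3-en-2-one
Product: 16 (3E,6R)-6-Ar-7-chloro-1-diazohept-3-en-2-one, via trifluoroacetyl diketone 15 (not isolated)
Conditions: LiHMDS, THF, −78 °C; CF3CO2CH2CF3; then MsN3, Et3N, H2O, MeCN, rt
Reagents that add atoms: methanesulfonyl azide, CS(=O)(=O)N=[N+]=[N-]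
Why: Detrifluoroacetylative diazo transfer (Regitz type) works because kinetic enolisation at the methyl group and Claisen-type trifluoroacetylation activate that carbon for transfer from the sulfonyl azide, after which the trifluoroacetyl group is lost, and it avoids the dipolar cycloaddition that spoils acylation of diazomethane by unsaturated acid chlorides.

Step 12
Reactants: 17 methyl pent-4-ynoate
Product: 18 2-methylhex-5-yn-2-ol
Conditions: MeMgBr (3.3 equiv), THF, 0 °C → rt; aq NH4Cl
Reagents that add atoms: methylmagnesium bromide, C[Mg]Br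
Why: Double Grignard addition to the ester gives the tertiary alcohol, the third equivalent being taken up reversibly by the acetylenic C–H.

Step 13
Reactants: 18 2-methylhex-5-yn-2-ol
Product: 19 triethyl[(2-methylhex-5-yn-2-yl)oxy]silane
Conditions: Et3SiOTf, 2,6-lutidine, CH2Cl2, −78 → 0 °C
Reagents that add atoms: triethylsilyl trifluoromethanesulfonate, CC[Si](CC)(CC)OS(=O)(=O)C(F)(F)F
Why: Silylation by the silyl triflate with a hindered pyridine base protects the tertiary alcohol against the strong bases and the ketene to come, and it avoids the lactone that a 4-hydroxy ester precursor would form.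

Step 14
Reactants: 19 triethyl[(2-methylhex-5-yn-2-yl)oxy]silane
Product: 22 5-methyl-5-(triethylsilyloxy)-1-(triisopropylsilyloxy)hex-1-yne, via lithium acetylide 20 (not isolated), via lithium ynolate 21 (not isolated)
Conditions: LiHMDS (2.2 equiv), t-BuOOH, THF, −78 → 0 °C; then i-Pr3SiOTf, −78 °C
Reagents that add atoms: tert-butyl hydroperoxide, CC(C)(C)OO; triisopropylsilyl trifluoromethanesulfonate, CC(C)[Si](C(C)C)(C(C)C)OS(=O)(=O)C(F)(F)F
Why: Oxidation of the lithium acetylide by lithium tert-butyl peroxide gives the lithium ynolate, which the bulky silyl triflate captures on oxygen (ynolate O-silylation) to give the siloxyalkyne.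

Step 15
Reactants: 16 (3E,6R)-6-Ar-7-chloro-1-diazohept-3-en-2-one; 22 5-methyl-5-(triethylsilyloxy)-1-(triisopropylsilyloxy)hex-1-yne
Product: 26 6-[(2R)-2-Ar-3-chloropropyl]-2-[3-methyl-3-(triethylsilyloxy)butyl]-3-(triisopropylsilyloxy)phenol, via vinylketene 23 (not isolated), via vinylcyclobutenone 24 (not isolated), via dienylketene 25 (not isolated)
Conditions: 22 (1.5 equiv), hν (300 nm, Pyrex), ClCH2CH2Cl, 25 °C; then 80 °C, dark
Reagents that add atoms: none
Why: Light expels dinitrogen and photochemical Wolff rearrangement (vinyl shift) gives vinylketene 23, whose carbonyl carbon (future C8a) bonds to the nucleophilic chain-bearing carbon of 22 (C8) while its α-carbon (C6) bonds to the siloxy carbon (C7) in a [2+2] cycloaddition to cyclobutenone 24. 4π electrocyclic opening of 24 gives dienylketene 25, and 6π electrocyclisation between the ketene carbon and C4a followed by tautomerisation gives the phenol; this is the Danheiser benzannulation in its diazo ketone (second-generation) form with a siloxyalkyne, a known route to resorcinol monosilyl ethers. Ring A is the only ring that persists and it closes by 6π electrocyclisation, the four-membered ring of 24 being formed by [2+2] and opened again. No new stereocentre remains, because the ring CH of 24 becomes aromatic and C3 lies two bonds from any reacting atom. The step needs only regiocontrol in the ketene–alkyne union, which the polarisation of the silyl ynol ether secures, and the (E)-alkene of 16 keeps the C4 hydrogens away from the ketene so that no 1,5-hydrogen shift competes. The C8a hydroxyl emerges free beside the chloropropyl arm and O7 carries the triisopropylsilyl group.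

Step 16
Reactants: 26 6-[(2R)-2-Ar-3-chloropropyl]-2-[3-methyl-3-(triethylsilyloxy)butyl]-3-(triisopropylsilyloxy)phenol
Product: 28 (3R)-3-Ar-8-[3-methyl-3-(triethylsilyloxy)butyl]-7-(triisopropylsilyloxy)-3,4-dihydro-2H-chromene, via alkyl iodide 27 (not isolated)
Conditions: Cs2CO3, NaI (0.2 equiv), MeCN, 60 °C
Reagents that add atoms: none
Why: Intramolecular Williamson etherification with iodide catalysis (Finkelstein exchange) closes ring C by 6-exo-tet attack of the C8a phenoxide on C2, a carbon next to but not at the stereocentre, while the acetal-capped ring B oxygens cannot compete.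

Step 17
Reactants: 28 (3R)-3-Ar-8-[3-methyl-3-(triethylsilyloxy)butyl]-7-(triisopropylsilyloxy)-3,4-dihydro-2H-chromene
Product: 30 4-[(3R)-8-[3-methyl-3-(triethylsilyloxy)butyl]-7-(triisopropylsilyloxy)-3,4-dihydro-2H-chromen-3-yl]-6-(2-methylbut-3-en-2-yl)benzene-1,3-diol, via bis(trimethylsilyl) ether 29 (not isolated)
Conditions: Me3SiOTf (6 equiv), 2,2'-bipyridyl (9 equiv), MeCN, 0 °C → rt; then H2O
Reagents that add atoms: none
Why: Silyl triflate activation of the aryl methoxymethyl ethers with 2,2'-bipyridyl as acceptor of the acetal carbon gives aryl trimethylsilyl ethers that hydrolyse on work-up, a non-protic acetal cleavage that should spare the tertiary silyl ether, the vinyl group and the hindered aryl silyl ether, while O7 stays capped so that no dimethylchroman can form.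

Step 18
Reactants: 30 4-[(3R)-8-[3-methyl-3-(triethylsilyloxy)butyl]-7-(triisopropylsilyloxy)-3,4-dihydro-2H-chromen-3-yl]-6-(2-methylbut-3-en-2-yl)benzene-1,3-diol
Product: 31 4-[(3R)-7-hydroxy-8-(3-hydroxy-3-methylbutyl)-3,4-dihydro-2H-chromen-3-yl]-6-(2-methylbut-3-en-2-yl)benzene-1,3-diol
Conditions: Bu4NF (5 equiv), AcOH (5 equiv), THF, 0 → 40 °C, under argon
Reagents that add atoms: none
Why: Fluoride-mediated desilylation through pentacoordinate silicon, buffered with acetic acid, removes the aryl triisopropylsilyl and the tertiary triethylsilyl group and should give the target without strong acid or base.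

Compound list
1 | 4-bromobenzene-1,3-diol (4-bromoresorcinol) | Oc1ccc(Br)c(O)c1 | starting material
2 | 1-bromo-2,4-bis(methoxymethoxy)benzene | COCOc1ccc(Br)c(OCOC)c1 | intermediate
3 | 2-methylpropanal | CC(C)C=O | starting material
4 | 2-[2,4-bis(methoxymethoxy)phenyl]-2-methylpropanal | CC(C)(C=O)c1ccc(OCOC)cc1OCOC | intermediate
5 | 2,4-bis(methoxymethoxy)-1-(2-methylbut-3-en-2-yl)benzene | C=CC(C)(C)c1ccc(OCOC)cc1OCOC | intermediate
6 | 1-bromo-2,4-bis(methoxymethoxy)-5-(2-methylbut-3-en-2-yl)benzene | C=CC(C)(C)c1cc(Br)c(OCOC)cc1OCOC | intermediate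
7 | [2,4-bis(methoxymethoxy)-5-(2-methylbut-3-en-2-yl)phenyl]lithium | [Li]c1cc(C(C)(C)C=C)c(OCOC)cc1OCOC | intermediate (not isolated)
8 | [2,4-bis(methoxymethoxy)-5-(2-methylbut-3-en-2-yl)phenyl]boronic acid | OB(O)c1cc(C(C)(C)C=C)c(OCOC)cc1OCOC | intermediate
9 | furan-2(5H)-one | O=C1OCC=C1 | starting material
10 | (4R)-4-[2,4-bis(methoxymethoxy)-5-(2-methylbut-3-en-2-yl)phenyl]oxolan-2-one | O=C1C[C@@H](CO1)c1cc(C(C)(C)C=C)c(OCOC)cc1OCOC | intermediate
11 | (3R)-3-[2,4-bis(methoxymethoxy)-5-(2-methylbut-3-en-2-yl)phenyl]-4-hydroxy-N-methoxy-N-methylbutanamide | CON(C)C(=O)C[C@@H](CO)c1cc(C(C)(C)C=C)c(OCOC)cc1OCOC | intermediate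
12 | (3R)-3-[2,4-bis(methoxymethoxy)-5-(2-methylbut-3-en-2-yl)phenyl]-4-chloro-N-methoxy-N-methylbutanamide | CON(C)C(=O)C[C@@H](CCl)c1cc(C(C)(C)C=C)c(OCOC)cc1OCOC | intermediate
13 | (3R)-3-[2,4-bis(methoxymethoxy)-5-(2-methylbut-3-en-2-yl)phenyl]-4-chlorobutanal | O=CC[C@@H](CCl)c1cc(C(C)(C)C=C)c(OCOC)cc1OCOC | intermediate
14 | (3E,6R)-6-[2,4-bis(methoxymethoxy)-5-(2-methylbut-3-en-2-yl)phenyl]-7-chlorohept-3-en-2-one | CC(=O)/C=C/C[C@@H](CCl)c1cc(C(C)(C)C=C)c(OCOC)cc1OCOC | intermediate
15 | (5E,8R)-8-[2,4-bis(methoxymethoxy)-5-(2-methylbut-3-en-2-yl)phenyl]-9-chloro-1,1,1-trifluoronon-5-ene-2,4-dione | O=C(CC(=O)/C=C/C[C@@H](CCl)c1cc(C(C)(C)C=C)c(OCOC)cc1OCOC)C(F)(F)F | intermediate (not isolated)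
16 | (3E,6R)-6-[2,4-bis(methoxymethoxy)-5-(2-methylbut-3-en-2-yl)phenyl]-7-chloro-1-diazohept-3-en-2-one | [N-]=[N+]=CC(=O)/C=C/C[C@@H](CCl)c1cc(C(C)(C)C=C)c(OCOC)cc1OCOC | intermediate (key-step precursor)
17 | methyl pent-4-ynoate | C#CCCC(=O)OC | starting material
18 | 2-methylhex-5-yn-2-ol | C#CCCC(C)(C)O | intermediate
19 | triethyl[(2-methylhex-5-yn-2-yl)oxy]silane | C#CCCC(C)(C)O[Si](CC)(CC)CC | intermediate
20 | [5-methyl-5-(triethylsilyloxy)hex-1-yn-1-yl]lithium | [Li]C#CCCC(C)(C)O[Si](CC)(CC)CC | intermediate (not isolated)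
21 | lithium 5-methyl-5-(triethylsilyloxy)hex-1-yn-1-olate | [Li]OC#CCCC(C)(C)O[Si](CC)(CC)CC | intermediate (not isolated)
22 | 5-methyl-5-(triethylsilyloxy)-1-(triisopropylsilyloxy)hex-1-yne | CC(C)[Si](C(C)C)(C(C)C)OC#CCCC(C)(C)O[Si](CC)(CC)CC | intermediate (key-step precursor)
23 | (3E,6R)-6-[2,4-bis(methoxymethoxy)-5-(2-methylbut-3-en-2-yl)phenyl]-7-chlorohepta-1,3-dien-1-one | O=C=C/C=C/C[C@@H](CCl)c1cc(C(C)(C)C=C)c(OCOC)cc1OCOC | intermediate (not isolated)
24 | 4-[(1E,4R)-4-aryl-5-chloropent-1-en-1-yl]-2-[3-methyl-3-(triethylsilyloxy)butyl]-3-(triisopropylsilyloxy)cyclobut-2-en-1-one, both epimers at the ring CH | O=C1C(CCC(C)(C)O[Si](CC)(CC)CC)=C(O[Si](C(C)C)(C(C)C)C(C)C)C1/C=C/C[C@@H](CCl)c1cc(C(C)(C)C=C)c(OCOC)cc1OCOC | intermediate (not isolated)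
25 | (3E,5E,8R)-8-aryl-9-chloro-2-[3-methyl-3-(triethylsilyloxy)butyl]-3-(triisopropylsilyloxy)nona-1,3,5-trien-1-one | O=C=C(CCC(C)(C)O[Si](CC)(CC)CC)/C(O[Si](C(C)C)(C(C)C)C(C)C)=C\C=C\C[C@@H](CCl)c1cc(C(C)(C)C=C)c(OCOC)cc1OCOC | intermediate (not isolated)
26 | 6-[(2R)-2-aryl-3-chloropropyl]-2-[3-methyl-3-(triethylsilyloxy)butyl]-3-(triisopropylsilyloxy)phenol | Oc1c(CCC(C)(C)O[Si](CC)(CC)CC)c(O[Si](C(C)C)(C(C)C)C(C)C)ccc1C[C@@H](CCl)c1cc(C(C)(C)C=C)c(OCOC)cc1OCOC | intermediate (key-step product)
27 | 6-[(2R)-2-aryl-3-iodopropyl]-2-[3-methyl-3-(triethylsilyloxy)butyl]-3-(triisopropylsilyloxy)phenol | Oc1c(CCC(C)(C)O[Si](CC)(CC)CC)c(O[Si](C(C)C)(C(C)C)C(C)C)ccc1C[C@@H](CI)c1cc(C(C)(C)C=C)c(OCOC)cc1OCOC | intermediate (not isolated)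
28 | (3R)-3-[2,4-bis(methoxymethoxy)-5-(2-methylbut-3-en-2-yl)phenyl]-8-[3-methyl-3-(triethylsilyloxy)butyl]-7-(triisopropylsilyloxy)-3,4-dihydro-2H-chromene | C=CC(C)(C)c1cc([C@@H]2COc3c(ccc(O[Si](C(C)C)(C(C)C)C(C)C)c3CCC(C)(C)O[Si](CC)(CC)CC)C2)c(OCOC)cc1OCOC | intermediate
29 | (3R)-3-[5-(2-methylbut-3-en-2-yl)-2,4-bis(trimethylsilyloxy)phenyl]-8-[3-methyl-3-(triethylsilyloxy)butyl]-7-(triisopropylsilyloxy)-3,4-dihydro-2H-chromene | C=CC(C)(C)c1cc([C@@H]2COc3c(ccc(O[Si](C(C)C)(C(C)C)C(C)C)c3CCC(C)(C)O[Si](CC)(CC)CC)C2)c(O[Si](C)(C)C)cc1O[Si](C)(C)C | intermediate (not isolated)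
30 | 4-[(3R)-8-[3-methyl-3-(triethylsilyloxy)butyl]-7-(triisopropylsilyloxy)-3,4-dihydro-2H-chromen-3-yl]-6-(2-methylbut-3-en-2-yl)benzene-1,3-diol | C=CC(C)(C)c1cc([C@@H]2COc3c(ccc(O[Si](C(C)C)(C(C)C)C(C)C)c3CCC(C)(C)O[Si](CC)(CC)CC)C2)c(O)cc1O | intermediate
31 | 4-[(3R)-7-hydroxy-8-(3-hydroxy-3-methylbutyl)-3,4-dihydro-2H-chromen-3-yl]-6-(2-methylbut-3-en-2-yl)benzene-1,3-diol (CNP0420388.1) | C=CC(C)(C)c1cc([C@@H]2COc3c(ccc(O)c3CCC(C)(C)O)C2)c(O)cc1O | target

Total step count: 18. Longest linear sequence: 15 steps (steps 1–11, then 15–18); the siloxyalkyne branch is steps 12–14.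

Steps most likely to fail

1. Step 15 (benzannulation). The vinylketene may be lost to dimerisation or to acylation of the product phenol before the siloxyalkyne captures it, or the cyclobutenone may fail to open and reclose. The fallback sets out from 16 (with alkyne 19) and returns at 26. C-silylation of 16 with i-Pr3SiOTf and i-Pr2NEt in Et2O–hexane should give the silyl diazo enone (3E,6R)-6-Ar-7-chloro-1-diazo-1-(triisopropylsilyl)hept-3-en-2-one F1. Photochemical Wolff rearrangement of it in benzene, with no trapping partner present, should give the stable, chromatographable silylvinylketene (3E,6R)-6-Ar-7-chloro-2-(triisopropylsilyl)hepta-1,3-dien-1-one F2. F2 is then added to lithium ynolate 21 (made from 19 as in step 14, leaving out the silyl triflate) in THF at −78 °C → rt. This is the known ynolate benzannulation of silylvinylketenes: C-acylation of the ynolate at the ketene carbonyl, 6π closure of the oxido dienylketene and carbon-to-oxygen silyl shift. It should place the free hydroxyl at C8a and the triisopropylsilyl ether at C7, which is 26 after aqueous NH4Cl.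

2. Step 6 (conjugate arylation). Protodeboronation of the electron-rich ortho-alkoxy boronic acid may outrun insertion of the sluggish butenolide, or facial discrimination may be poor. The fallback sets out from 8 and returns at 10. Suzuki–Miyaura coupling of 8 with commercial 4-bromofuran-2(5H)-one (Pd(PPh3)4, KF, THF/H2O, 50 °C) should give the butenolide 4-Ar-furan-2(5H)-one F3. Copper hydride asymmetric conjugate reduction (CuCl2·2H2O, p-Tol-BINAP, NaOt-Bu, polymethylhydrosiloxane, t-AmOH, toluene) is a known route to β-aryl-γ-butyrolactones and should leave the unactivated vinyl group alone. The ligand enantiomer is chosen by correlation to give (R)-10.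

3. Step 2 (α-arylation). Oxidative addition to the electron-rich, ortho-substituted bromide may be slow, so that the enolate is consumed by aldol self-condensation. The fallback sets out from 1 and returns at 6, bypassing 2, 4 and 5. Monoalkylation of 1 with 1-bromo-3-methylbut-2-ene (K2CO3, acetone) at the less hindered hydroxyl para to bromine should give 2-bromo-5-[(3-methylbut-2-en-1-yl)oxy]phenol F4, with the regioisomeric ether removed by chromatography. Aromatic Claisen rearrangement (EtOH/H2O, 130 °C, sealed tube) moves the prenyl group with allylic inversion to the free ortho carbon and should give 4-bromo-6-(2-methylbut-3-en-2-yl)benzene-1,3-diol F5. MOMCl and i-Pr2NEt then give 6.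

Further compounds
F1 | step 15 | (3E,6R)-6-[2,4-bis(methoxymethoxy)-5-(2-methylbut-3-en-2-yl)phenyl]-7-chloro-1-diazo-1-(triisopropylsilyl)hept-3-en-2-one | [N-]=[N+]=C([Si](C(C)C)(C(C)C)C(C)C)C(=O)/C=C/C[C@@H](CCl)c1cc(C(C)(C)C=C)c(OCOC)cc1OCOC
F2 | step 15 | (3E,6R)-6-[2,4-bis(methoxymethoxy)-5-(2-methylbut-3-en-2-yl)phenyl]-7-chloro-2-(triisopropylsilyl)hepta-1,3-dien-1-one | O=C=C([Si](C(C)C)(C(C)C)C(C)C)/C=C/C[C@@H](CCl)c1cc(C(C)(C)C=C)c(OCOC)cc1OCOC
F3 | step 6 | 4-[2,4-bis(methoxymethoxy)-5-(2-methylbut-3-en-2-yl)phenyl]furan-2(5H)-one | O=C1C=C(CO1)c1cc(C(C)(C)C=C)c(OCOC)cc1OCOC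
F4 | step 2 | 2-bromo-5-[(3-methylbut-2-en-1-yl)oxy]phenol | CC(C)=CCOc1ccc(Br)c(O)c1
F5 | step 2 | 4-bromo-6-(2-methylbut-3-en-2-yl)benzene-1,3-diol | C=CC(C)(C)c1cc(Br)c(O)cc1O
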